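## Structural features

The target is a trans-fused decalin of the eudesmane type (ring A = C1–C5 with C10, ring B = C5–C10). C1 is joined to an exocyclic benzylic carbon C9′ that also carries an isobutyl group and a fully substituted 3,5-diformyl-2,4,6-trihydroxyphenyl ring. Five stereocentres are contiguous (C9′–C1–C10–C5–C4) and C7 on ring B is the sixth. C10 is quaternary (angular methyl); the C1 and C7 substituents are equatorial and cis to that methyl; H-5 is anti to it; the C4 hydroxyl is axial and syn to it. The fragile groups are the two tertiary carbinols (C4 and C11, which ionise or dehydrate with acid), the electron-rich phloroglucinol dialdehyde and the benzylic C9′–H. The real difficulty is the quaternary C10 in the middle of the contiguous array, together with C9′, which lies outside the rings and can be controlled only from C1. A hidden difficulty is C5: next to a C4 carbonyl it is epimerisable, and the trans preference of a 10-methyl-1-decalone is small. The key step exploits the fact that ring A, with oxygen at C4, a methyl on C10 and a one-carbon unit on C1, is the carbon pattern of 1. C5 and C10 are the α- and β-carbons of its enone, so ring B (C5–C6–C7–C8–C9–C10) can close by a C9 radical bonding to C10.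

## Logic of the disconnections

20 to 19: the three aryl O–CH3 bonds are cut. The phenols stay masked through every organometallic and cationic step, and only three methyl groups separate 19 from 20. The forward step must be a demethylation that spares aldehydes and tertiary alcohols; a thiolate fits because each methoxy group is ortho or para to a formyl group.

19 to 17 to 16: the two aryl–CHO bonds are cut. Formyl groups would not survive the aryllithium, cation and hydrogenation steps, so they are put on last through the dibromide. The demand is a double halogen–metal exchange in the presence of two alkoxides.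

16 to 15 to 14: the C9′–CH2 bond of the isobutyl group is cut. The trimethoxyphenyl group makes C9′ an exceptionally stabilised cation, and a four-carbon allylsilane supplies the isobutyl carbons. The side chain is thereby reduced to an aldehyde, an arene and a silane. The forward step must bond to the cation face anti to C10 and must ionise only the benzylic carbinol, not the tertiary ones.

14 to 11 and 12: the aryl–C9′ bond is cut. All ring positions of 12 are equivalent, so metalation is unambiguous. The demand is an excess of the aryllithium, because two hydroxyl groups are free.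

11 to 10 to 9 to 8: the C4–CH3 bond and both C11–CH3 bonds are cut, and the C1 carbon is taken back to the ester level. One methyl nucleophile supplies all three methyl groups and removes the C4 carbonyl, which locks C5. The demand is chemoselectivity by steric hindrance (the C1 ester next to quaternary C10 must survive) and equatorial attack at C4.

8 to 7: the C9–C10 bond is cut. This opens ring B and removes the quaternary centre and the C5 stereocentre, leaving a monocyclic enone. The forward step must close 6-endo onto a fully substituted β-carbon faster than the radical is reduced, anti to the C1 ester, with hydrogen then delivered to C5 anti to the new angular methyl. 7 must be the isomer whose C7 is already matched.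

7 to 6 to 3: the C9–I bond is traced back to the lactone C–O bond, and the single stereoisomer to the mixture. The lactone masks the iodo ester during the enolate step, where a free halide would be displaced by the adduct enolate. The demands are a lactone opening that leaves the ethyl ester alone and a resolution placed after the last acidic or basic step, because H-1 is labile.

3 to 1 and 2: the C5–C6 bond is cut, which leads to two commercial compounds. The demand is that the ambident dienolate of 1 reacts through C5 and not through C1.

## Other disconnections considered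

Alternative 1: The aryl–C9′, C9′–C1 and C5–C10 bonds are cut in one operation. In the forward sense 2,4,6-trihydroxybenzene-1,3-dicarbaldehyde A3 and 3-methylbutanal A4 condense to the ortho-quinone methide A5. C1 of (7S)-hedycaryol A2 attacks C9′ of A5, C5 captures the C10 cation across the ten-membered ring, and the C4 cation loses a proton to give the 3-ene A1. A Markovnikov hydration of A1 must then deliver the axial C4 hydroxyl.
- In its favour: three C–C bonds, both rings and four stereocentres form at once; C7 and the C11 carbinol are already in A2; the aryl dialdehyde enters complete and unprotected, so no late aryl functionalisation is needed. On step economy from A2 it is clearly the better plan, and on the trans ring fusion it is at least the equal, since a chair-like transannular closure gives it naturally.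
- Against it here: A2 is not commercial, is thermally labile (Cope rearrangement) and cyclises on its own with acid, so the saved steps are partly hidden in its preparation. A5 may also react as a heterodiene. Nothing designed controls C9′ or the face of A2 that is attacked. The C4 cation can end in several ways. The final hydration must be regio- and stereoselective beside phenolic aldehydes; a hydrogen-atom-transfer hydration would probably give the equatorial alcohol, whereas oxymercuration with trans-diaxial opening would fit.
- Comparison: the chosen plan is longer and needs a resolution, but each stereocentre has an identifiable control element and the starting materials are commercial.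

Alternative 2: The C4–C5 bond is cut. In the forward sense a chiral N-heterocyclic carbene converts the C4 aldehyde of the 4,4-disubstituted cyclohexadienone A7 into an acyl anion equivalent that adds to C5 of one enone arm, giving the cis-fused diketone A6.
- In its favour: the quaternary C10 is set by a catalyst and not by a resolution, which is a point where it is better than the chosen plan. No radical reagent is needed, the C4 carbonyl is in place for the methyl addition, and C9′ and C1 are settled at an acyclic stage, away from the tertiary carbinols.
- Against it here: A6 is cis-fused, so C5 must be inverted by an equilibration whose outcome is doubtful and which now also risks β-elimination toward the C7 ketone. Ring B arrives with a C7 ketone and a C8=C9 alkene, so the C7 stereocentre and the three-carbon carbinol unit still have to be built, with the two ketones differentiated. A7 already contains the C9′/C1 pair and a quaternary dienone carbon bearing a secondary alkyl group, so it is at least as hard to make as 7. The existing C1 centre makes the two enone arms diastereotopic, so the catalyst must override the substrate.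
- Comparison: better absolute control at C10, equal in closing one ring, worse in overall length and in the work left on ring B.

Alternative 3: The C7–C8 bond is cut. In the forward sense dilute aqueous mineral acid makes the C8 aldehyde of A9 bond to C7 of the prenyl group on C5; ring B closes and the C11 cation is trapped by water, giving the hydroxy decalone A8.
- In its favour: ring B, the equatorial C7 substituent and the C11 carbinol arise together through a chair transition state with a cheap reagent. Only one ester is left, so the ester differentiation of step 5 disappears, which is a point where it is better than the chosen plan. On ring A it is the equal, since it uses the same Hagemann-type ring.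
- Against it here: the quaternary C10 with its two-carbon aldehyde arm must already be present in A9, which means an intermolecular conjugate addition to a tetrasubstituted enone, harder than the intramolecular radical closure. The extra C8 hydroxyl must be removed beside two tertiary alcohols (two more steps, for example Barton–McCombie). The acid may cause an aldol reaction of the aldehyde with C3, or ene-type termination without hydration.
- Comparison: equal in strategy for ring A, better for C11, worse for C10 and no shorter.

Key step: step 4

Remark on the chemistry (assumption): cis- and trans-fused 10-methyl-1-decalones are taken to be close in energy (angular methyl, 3-alkyl ketone effect). C5 is therefore set by kinetic hydrogen transfer in step 4 and locked in step 5, and 8 is never equilibrated with base.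

Remark on the precursor: 6 has two stereocentres and is a set of four stereoisomers, not one racemate. Only the isomer with (1S) and the matched C7 is carried on as 7, so no epimerisation at C7 (which would drag C5 along) is needed after ring closure. No connectivity or stereodescriptor of 7, 8 or 20 needed correction; only the CIP letters change with the substituents.

Remark on names: C-labels in the text are those defined under Structural features; names use IUPAC ring locants.

Step 1
Reactants: 1 ethyl 2-methyl-4-oxocyclohex-2-ene-1-carboxylate (racemic); 2 3-methylideneoxolan-2-one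
Product: 3 ethyl 2-methyl-4-oxo-3-[(2-oxooxolan-3-yl)methyl]cyclohex-2-ene-1-carboxylate (four stereoisomers)
Conditions: t-BuOK (0.2 equiv), t-BuOH–THF, 0 °C to rt; 2 added slowly to 1 (1.3 equiv); AcOH quench
Reagents that add atoms: none
Why: Michael addition of the extended dienolate of 1; like its well-known alkylation it should go through the ketone α-carbon C5, the unhindered terminus, because C1 carries the ester and would become quaternary. Proton transfer restores the tetrasubstituted enone; C1 and C7 are not controlled here.

Step 2
Reactants: 3
Product: 6 ethyl 3-[4-iodo-2-(methoxycarbonyl)butyl]-2-methyl-4-oxocyclohex-2-ene-1-carboxylate (four stereoisomers), via silyl ester 4 (not isolated), via iodo acid 5 (not isolated)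
Conditions: Me3SiI (1.3 equiv), CH2Cl2, 0 °C to rt; H2O; crude acid, Me3SiCHN2, MeOH–PhMe, 0 °C
Reagents that add atoms: iodotrimethylsilane C[Si](C)(C)I; (trimethylsilyl)diazomethane C[Si](C)(C)C=[N+]=[N-]
Why: silyl iodide opening of a γ-lactone by alkyl–oxygen cleavage (iodide attacks C9 of the O-silylated lactone), which should be faster than dealkylation of the acyclic ethyl ester. The acid is methylated with the diazoalkane and not in acidic methanol, so that the C1 ester stays ethyl and the C7 ester is methyl.

Step 3
Reactants: 6
Product: 7 ethyl (1S)-3-[(2R)-4-iodo-2-(methoxycarbonyl)butyl]-2-methyl-4-oxocyclohex-2-ene-1-carboxylate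
Conditions: preparative SFC, amylose tris(3,5-dimethylphenylcarbamate) phase, CO2–i-PrOH, rt; used at once
Reagents that add atoms: none
Why: resolution by chromatography on a chiral stationary phase, placed after the last acidic or basic step because H-1 (α to the ester and vinylogously α to the ketone) is labile. The isomer taken has C1 set for facial control and C7 matched, so that its ester is equatorial after ring closure.

Step 4
Reactants: 7
Product: 8 1-ethyl 6-methyl (1S,4aS,6S,8aS)-8a-methyl-4-oxodecahydronaphthalene-1,6-dicarboxylate
Conditions: (Me3Si)3SiH (1.3 equiv), AIBN (0.2 equiv), syringe pump over 8 h, PhMe (0.01 M), 90 °C; neutral work-up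
Reagents that add atoms: none
Why: Radical chain: the silyl radical abstracts iodine, the primary C9 radical adds to C10 (the β-carbon of the enone), and the resulting C5 α-keto radical takes hydrogen from the silane. The closest known reaction type is the tin- or silicon-hydride-mediated 6-endo cyclisation of alkyl radicals tethered to the α-carbon of cyclohex-2-enones, which gives 1-decalones; a fully substituted β-carbon is the extension. Ring B closes 6-endo-trig; the 5-exo mode would attack the electron-rich α-carbon C5 with a nucleophilic radical, make a spiro centre and leave an unstabilised tertiary radical. C10 is controlled by C1: the ester sits pseudoaxial to avoid the C10 methyl (1,2-allylic strain) and the radical bonds anti to it, so methyl and ester end cis. C5 is controlled by the new angular methyl: hydrogen should reach the planar C5 radical from the opposite face, axially on the chair of ring B, giving the trans fusion under kinetic control. C7 is carried through unchanged, and in 7 it is matched so that its ester is equatorial in the chair transition state that uses the same enone face. The selectivity needed is cyclisation before reduction of the primary radical; high dilution, slow addition and the slower hydrogen donor should secure it. The product is kept away from base because the trans preference of such decalones is small.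

Step 5
Reactants: 8
Product: 9 ethyl (1S,4R,4aS,6S,8aS)-4-hydroxy-6-(2-hydroxypropan-2-yl)-4,8a-dimethyldecahydronaphthalene-1-carboxylate
Conditions: MeMgBr (4 equiv), CeCl3 (4 equiv, anhydrous), THF, −78 to 0 °C; aq NH4Cl
Reagents that add atoms: methylmagnesium bromide C[Mg]Br
Why: organocerium 1,2-addition: the non-basic methyl nucleophile should add to the C4 ketone without enolising C5 and twice to the unhindered C7 methyl ester, while the C1 ethyl ester, on a carbon flanked by quaternary C10, is left. Methyl enters C4 equatorially, opposite the axial C10 methyl, which gives the axial hydroxyl (4R).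

Step 6
Reactants: 9
Product: 10 (1R,4S,4aR,7S,8aS)-4-(hydroxymethyl)-7-(2-hydroxypropan-2-yl)-1,4a-dimethyldecahydronaphthalen-1-ol
Conditions: LiAlH4 (4 equiv), THF, 0 °C to reflux; H2O–NaOH work-up
Reagents that add atoms: none
Why: hydride reduction of the hindered ester to the primary alcohol; the tertiary alcohols are only deprotonated and no stereocentre is touched.

Step 7
Reactants: 10
Product: 11 (1S,4R,4aS,6S,8aS)-4-hydroxy-6-(2-hydroxypropan-2-yl)-4,8a-dimethyldecahydronaphthalene-1-carbaldehyde
Conditions: Dess–Martin periodinane (1.3 equiv), CH2Cl2, 0 °C to rt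
Reagents that add atoms: none
Why: Dess–Martin oxidation of the only oxidisable (primary) alcohol; the near-neutral conditions should keep the equatorial, thermodynamically preferred configuration at C1.

Step 8
Reactants: 11; 12 1,3,5-trimethoxybenzene
Product: 14 (1R,4S,4aR,7S,8aS)-4-[hydroxy(2,4,6-trimethoxyphenyl)methyl]-7-(2-hydroxypropan-2-yl)-1,4a-dimethyldecahydronaphthalen-1-ol (both carbinol epimers), via 2,4,6-trimethoxyphenyllithium 13 (not isolated)
Conditions: 12 (3.6 equiv), n-BuLi (3.5 equiv), THF, 0 °C to rt, 1 h; then 11, −78 to 0 °C; aq NH4Cl
Reagents that add atoms: none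
Why: directed ortho-lithiation of the arene (every ring position is equivalent and flanked by two methoxy groups) followed by 1,2-addition to the aldehyde; two equivalents are spent on the hydroxyl groups. The carbinol configuration is irrelevant because the centre is ionised in the next step.

Step 9
Reactants: 14
Product: 15 (1R,4R,4aR,7S,8aS)-7-(2-hydroxypropan-2-yl)-1,4a-dimethyl-4-[(1R)-3-methyl-1-(2,4,6-trimethoxyphenyl)but-3-en-1-yl]decahydronaphthalen-1-ol
Conditions: CH2=C(CH3)CH2SiMe3 (3 equiv), BF3·OEt2 (3 equiv), CH2Cl2, −78 °C; aq NaHCO3
Reagents that add atoms: trimethyl(2-methylallyl)silane C=C(C)C[Si](C)(C)C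
Why: Hosomi–Sakurai-type allylation of a benzylic cation (SN1); the trimethoxyphenyl carbinol should ionise at −78 °C, far more readily than the tertiary alcohols. In the cation H-1 lies in the plane next to an ortho-methoxy group (1,3-allylic strain), C10 and C2 shield the two faces, and the silane should enter from the C2 side, anti to quaternary C10, which gives (9′R).

Step 10
Reactants: 15
Product: 16 (1R,4R,4aR,7S,8aS)-7-(2-hydroxypropan-2-yl)-1,4a-dimethyl-4-[(1R)-3-methyl-1-(2,4,6-trimethoxyphenyl)butyl]decahydronaphthalen-1-ol
Conditions: H2 (1 atm), Pd/C (10% palladium on carbon), EtOAc, rt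
Reagents that add atoms: none
Why: catalytic hydrogenation of the 1,1-disubstituted alkene to the isobutyl group; no stereocentre is formed and the aryl ethers and the benzylic C–C bond are not affected.

Step 11
Reactants: 16
Product: 17 (1R,4R,4aR,7S,8aS)-4-[(1R)-1-(3,5-dibromo-2,4,6-trimethoxyphenyl)-3-methylbutyl]-7-(2-hydroxypropan-2-yl)-1,4a-dimethyldecahydronaphthalen-1-ol
Conditions: NBS (2.1 equiv), MeCN, 0 °C, dark
Reagents that add atoms: N-bromosuccinimide O=C1CCC(=O)N1Br
Why: electrophilic aromatic bromination; the two free ring positions are equivalent and each is activated by two ortho and one para alkoxy group.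

Step 12
Reactants: 17
Product: 19 5-[(1R)-1-[(1R,4R,4aS,6S,8aR)-4-hydroxy-6-(2-hydroxypropan-2-yl)-4,8a-dimethyldecahydronaphthalen-1-yl]-3-methylbutyl]-2,4,6-trimethoxybenzene-1,3-dicarbaldehyde, via dilithiated arene bis-alkoxide 18 (not isolated)
Conditions: t-BuLi (6.5 equiv), THF, −78 °C; DMF (10 equiv), −78 to 0 °C; aq NH4Cl
Reagents that add atoms: N,N-dimethylformamide CN(C)C=O
Why: deprotonation of both hydroxyls, then double bromine–lithium exchange (each aryllithium is flanked by two coordinating methoxy groups) and Bouveault-type formylation with the formamide.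

Step 13
Reactants: 19
Product: 20 5-[(1R)-1-[(1R,4R,4aS,6S,8aR)-4-hydroxy-6-(2-hydroxypropan-2-yl)-4,8a-dimethyldecahydronaphthalen-1-yl]-3-methylbutyl]-2,4,6-trihydroxybenzene-1,3-dicarbaldehyde (target)
Conditions: NaSEt (10 equiv), DMF, 110 °C; cold 1 M HCl work-up
Reagents that add atoms: none
Why: nucleophilic (SN2) O-demethylation by thiolate; every methoxy group is ortho or para to a formyl group, so each phenoxide is a good leaving group. The conditions are not acidic, so the tertiary carbinols should survive.

## Compound list

1 | ethyl 2-methyl-4-oxocyclohex-2-ene-1-carboxylate (racemic) | CCOC(=O)C1CCC(=O)C=C1C | starting material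
2 | 3-methylideneoxolan-2-one | C=C1CCOC1=O | starting material
3 | ethyl 2-methyl-4-oxo-3-[(2-oxooxolan-3-yl)methyl]cyclohex-2-ene-1-carboxylate (four stereoisomers) | CCOC(=O)C1CCC(=O)C(CC2CCOC2=O)=C1C | intermediate
4 | ethyl 3-{4-iodo-2-[(trimethylsilyloxy)carbonyl]butyl}-2-methyl-4-oxocyclohex-2-ene-1-carboxylate (four stereoisomers) | CCOC(=O)C1CCC(=O)C(CC(CCI)C(=O)O[Si](C)(C)C)=C1C | intermediate
5 | 2-{[3-(ethoxycarbonyl)-2-methyl-6-oxocyclohex-1-en-1-yl]methyl}-4-iodobutanoic acid (four stereoisomers) | CCOC(=O)C1CCC(=O)C(CC(CCI)C(=O)O)=C1C | intermediate
6 | ethyl 3-[4-iodo-2-(methoxycarbonyl)butyl]-2-methyl-4-oxocyclohex-2-ene-1-carboxylate (four stereoisomers) | CCOC(=O)C1CCC(=O)C(CC(CCI)C(=O)OC)=C1C | intermediate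
7 | ethyl (1S)-3-[(2R)-4-iodo-2-(methoxycarbonyl)butyl]-2-methyl-4-oxocyclohex-2-ene-1-carboxylate | CCOC(=O)[C@H]1CCC(=O)C(C[C@H](CCI)C(=O)OC)=C1C | intermediate
8 | 1-ethyl 6-methyl (1S,4aS,6S,8aS)-8a-methyl-4-oxodecahydronaphthalene-1,6-dicarboxylate | CCOC(=O)[C@H]1CCC(=O)[C@H]2C[C@@H](C(=O)OC)CC[C@]12C | intermediate
9 | ethyl (1S,4R,4aS,6S,8aS)-4-hydroxy-6-(2-hydroxypropan-2-yl)-4,8a-dimethyldecahydronaphthalene-1-carboxylate | CCOC(=O)[C@H]1CC[C@@](C)(O)[C@H]2C[C@@H](C(C)(C)O)CC[C@]12C | intermediate
10 | (1R,4S,4aR,7S,8aS)-4-(hydroxymethyl)-7-(2-hydroxypropan-2-yl)-1,4a-dimethyldecahydronaphthalen-1-ol | OC[C@H]1CC[C@@](C)(O)[C@H]2C[C@@H](C(C)(C)O)CC[C@]12C | intermediate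
11 | (1S,4R,4aS,6S,8aS)-4-hydroxy-6-(2-hydroxypropan-2-yl)-4,8a-dimethyldecahydronaphthalene-1-carbaldehyde | O=C[C@H]1CC[C@@](C)(O)[C@H]2C[C@@H](C(C)(C)O)CC[C@]12C | intermediate
12 | 1,3,5-trimethoxybenzene | COc1cc(OC)cc(OC)c1 | starting material
13 | 2,4,6-trimethoxyphenyllithium | [Li]c1c(OC)cc(OC)cc1OC | intermediate
14 | (1R,4S,4aR,7S,8aS)-4-[hydroxy(2,4,6-trimethoxyphenyl)methyl]-7-(2-hydroxypropan-2-yl)-1,4a-dimethyldecahydronaphthalen-1-ol (both carbinol epimers) | COc1cc(OC)c(C(O)[C@H]2CC[C@@](C)(O)[C@H]3C[C@@H](C(C)(C)O)CC[C@]23C)c(OC)c1 | intermediate
15 | (1R,4R,4aR,7S,8aS)-7-(2-hydroxypropan-2-yl)-1,4a-dimethyl-4-[(1R)-3-methyl-1-(2,4,6-trimethoxyphenyl)but-3-en-1-yl]decahydronaphthalen-1-ol | C=C(C)C[C@@H](c1c(OC)cc(OC)cc1OC)[C@H]1CC[C@@](C)(O)[C@H]2C[C@@H](C(C)(C)O)CC[C@]12C | intermediate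
16 | (1R,4R,4aR,7S,8aS)-7-(2-hydroxypropan-2-yl)-1,4a-dimethyl-4-[(1R)-3-methyl-1-(2,4,6-trimethoxyphenyl)butyl]decahydronaphthalen-1-ol | CC(C)C[C@@H](c1c(OC)cc(OC)cc1OC)[C@H]1CC[C@@](C)(O)[C@H]2C[C@@H](C(C)(C)O)CC[C@]12C | intermediate
17 | (1R,4R,4aR,7S,8aS)-4-[(1R)-1-(3,5-dibromo-2,4,6-trimethoxyphenyl)-3-methylbutyl]-7-(2-hydroxypropan-2-yl)-1,4a-dimethyldecahydronaphthalen-1-ol | CC(C)C[C@@H](c1c(OC)c(Br)c(OC)c(Br)c1OC)[C@H]1CC[C@@](C)(O)[C@H]2C[C@@H](C(C)(C)O)CC[C@]12C | intermediate
18 | 3,5-dilithio derivative of 17 as its dilithium bis-alkoxide | CC(C)C[C@@H](c1c(OC)c([Li])c(OC)c([Li])c1OC)[C@H]1CC[C@@](C)(O[Li])[C@H]2C[C@@H](C(C)(C)O[Li])CC[C@]12C | intermediate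
19 | 5-[(1R)-1-[(1R,4R,4aS,6S,8aR)-4-hydroxy-6-(2-hydroxypropan-2-yl)-4,8a-dimethyldecahydronaphthalen-1-yl]-3-methylbutyl]-2,4,6-trimethoxybenzene-1,3-dicarbaldehyde | CC(C)C[C@@H](c1c(OC)c(C=O)c(OC)c(C=O)c1OC)[C@H]1CC[C@@](C)(O)[C@H]2C[C@@H](C(C)(C)O)CC[C@]12C | intermediate
20 | 5-[(1R)-1-[(1R,4R,4aS,6S,8aR)-4-hydroxy-6-(2-hydroxypropan-2-yl)-4,8a-dimethyldecahydronaphthalen-1-yl]-3-methylbutyl]-2,4,6-trihydroxybenzene-1,3-dicarbaldehyde | CC(C)C[C@@H](c1c(O)c(C=O)c(O)c(C=O)c1O)[C@H]1CC[C@@](C)(O)[C@H]2C[C@@H](C(C)(C)O)CC[C@]12C | target

## Step count and least certain steps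

Total: 13 steps. Longest linear sequence: 13 steps (1 to 20); 12 enters in step 8 without steps of its own.

Step 4 (key step). Most likely failure: hydrogen transfer to the primary C9 radical before the slow closure onto the fully substituted C10 (plain loss of iodine), or delivery of hydrogen to C5 from the methyl-bearing face. Fallback: a nickel-catalysed reductive conjugate cyclisation, which sets out from 7. With NiCl2(dme) (10 mol%), neocuproine, Mn powder and Et3SiCl in DMA at rt, zerovalent nickel and the chlorosilane should turn the enone into a 1-siloxyallylnickel species that takes up C9 and forms C9–C10 by reductive elimination. This gives the triethylsilyl enol ether F1. F1 is then protonated at C5 in a separate, controllable operation (Bu4NF–AcOH, THF, −78 °C), axially and anti to the angular methyl, and the sequence comes back to the route at 8.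

Step 1. Most likely failure: bond formation through C1 of the ambident dienolate (quaternary product), or a second addition and anionic oligomerisation of 2. Fallback: a neutral enamine Michael addition, which sets out from 1. Pyrrolidine (cat. TsOH, PhMe, removal of water) should give the dienamine F2. F2 should add to 2 through C5 (dioxane, 80 °C) to give the adduct enamine F3, which is hydrolysed in the same flask (aq AcOH–NaOAc) and comes back to the route at 3.

Step 2. Most likely failure: dealkylation of the ethyl ester alongside the lactone, or acid-induced side reactions of the enone. Fallback: base instead of silyl iodide, setting out from 3. LiOH (1.0 equiv, THF–H2O, 0 °C) should open only the lactone to the lithium hydroxy carboxylate F4. MeI in DMF should give the hydroxy methyl ester F5, which is used at once because it can relactonise. An Appel iodination (I2, PPh3, imidazole, CH2Cl2, 0 °C) comes back to the route at 6.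

Step 5. Most likely failure: addition of the methyl nucleophile to the C1 ester as well, or enolisation at C5 before addition. Fallback: the C1 carboxyl is protected as its carboxylate, setting out from 8.
- MeMgBr–CeCl3 (1.2 equiv, −78 °C) should touch only the ketone and give the hydroxy diester F6.
- KOH in MeOH–H2O at 60 °C should give the diacid F7 (C1 and C7 can only settle equatorial).
- Fischer esterification (MeOH, cat. Me3SiCl, rt) should esterify only the unhindered C7 acid, giving the monoester F8.
- Excess MeMgBr in THF should convert the ester into the carbinol while the magnesium carboxylate at C1 stays inert, giving the hydroxy acid F9.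
- LiAlH4 comes back to the route at 10.

Step 9. Most likely failure: a facial preference at the cation that is weak or opposite to the 1,3-allylic strain model, loss of H-1 from the cation with scrambling of C1, or ionisation of the tertiary carbinols if the temperature rises. Fallback for an opposite preference: the last bond to C9′ is made by hydride instead of carbon, setting out from 14.
- Dess–Martin oxidation should give the aryl ketone F10.
- 2-Methylallylmagnesium chloride (THF, 0 °C; allylic Grignard reagents add even to hindered ketones) should give the tertiary benzylic alcohol F11.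
- Hydrogenation (H2, Pd/C) should give the saturated tertiary alcohol F12.
- Ionic hydrogenation (Et3SiH, BF3·OEt2, CH2Cl2, −78 °C) should turn the same facial bias into the other configuration at C9′ and come back to the route at 16.

A merely weak preference is met by separating the C9′ epimers at 15.

Step 12. Most likely failure: an incomplete second bromine–lithium exchange, or protonation of the dilithiated arene before formylation, leaving one position without a formyl group. Fallback: carbon is introduced by cross-coupling, setting out from 17. A double Suzuki–Miyaura vinylation (potassium vinyltrifluoroborate, Pd(OAc)2, SPhos, K3PO4, PhMe–H2O, 90 °C) should give the divinylarene F13. A Lemieux–Johnson cleavage (cat. OsO4, NaIO4, 2,6-lutidine, dioxane–H2O) comes back to the route at 19.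

## Further compounds

F1 | step 4 | 1-ethyl 6-methyl (1S,6S,8aR)-8a-methyl-4-[(triethylsilyl)oxy]-1,2,3,5,6,7,8,8a-octahydronaphthalene-1,6-dicarboxylate | CCOC(=O)[C@H]1CCC(O[Si](CC)(CC)CC)=C2C[C@@H](C(=O)OC)CC[C@]12C
F2 | step 1 | ethyl 2-methyl-4-(pyrrolidin-1-yl)cyclohexa-1,3-diene-1-carboxylate | CCOC(=O)C1=C(C)C=C(N2CCCC2)CC1
F3 | step 1 | ethyl 2-methyl-3-[(2-oxooxolan-3-yl)methyl]-4-(pyrrolidin-1-yl)cyclohexa-1,3-diene-1-carboxylate (racemic) | CCOC(=O)C1=C(C)C(CC2CCOC2=O)=C(N2CCCC2)CC1
F4 | step 2 | lithium 2-{[3-(ethoxycarbonyl)-2-methyl-6-oxocyclohex-1-en-1-yl]methyl}-4-hydroxybutanoate (four stereoisomers) | CCOC(=O)C1CCC(=O)C(CC(CCO)C(=O)[O-])=C1C.[Li+]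
F5 | step 2 | ethyl 3-[4-hydroxy-2-(methoxycarbonyl)butyl]-2-methyl-4-oxocyclohex-2-ene-1-carboxylate (four stereoisomers) | CCOC(=O)C1CCC(=O)C(CC(CCO)C(=O)OC)=C1C
F6 | step 5 | 1-ethyl 6-methyl (1S,4R,4aS,6S,8aS)-4-hydroxy-4,8a-dimethyldecahydronaphthalene-1,6-dicarboxylate | CCOC(=O)[C@H]1CC[C@@](C)(O)[C@H]2C[C@@H](C(=O)OC)CC[C@]12C
F7 | step 5 | (1S,4R,4aS,6S,8aS)-4-hydroxy-4,8a-dimethyldecahydronaphthalene-1,6-dicarboxylic acid | OC(=O)[C@H]1CC[C@@](C)(O)[C@H]2C[C@@H](C(=O)O)CC[C@]12C
F8 | step 5 | (1S,4R,4aS,6S,8aS)-4-hydroxy-6-(methoxycarbonyl)-4,8a-dimethyldecahydronaphthalene-1-carboxylic acid | OC(=O)[C@H]1CC[C@@](C)(O)[C@H]2C[C@@H](C(=O)OC)CC[C@]12C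
F9 | step 5 | (1S,4R,4aS,6S,8aS)-4-hydroxy-6-(2-hydroxypropan-2-yl)-4,8a-dimethyldecahydronaphthalene-1-carboxylic acid | OC(=O)[C@H]1CC[C@@](C)(O)[C@H]2C[C@@H](C(C)(C)O)CC[C@]12C
F10 | step 9 | [(1S,4R,4aS,6S,8aS)-4-hydroxy-6-(2-hydroxypropan-2-yl)-4,8a-dimethyldecahydronaphthalen-1-yl](2,4,6-trimethoxyphenyl)methanone | COc1cc(OC)c(C(=O)[C@H]2CC[C@@](C)(O)[C@H]3C[C@@H](C(C)(C)O)CC[C@]23C)c(OC)c1
F11 | step 9 | tertiary benzylic alcohol from F10 and the 2-methylallyl Grignard reagent: 4-[1-hydroxy-3-methyl-1-(2,4,6-trimethoxyphenyl)but-3-en-1-yl] analogue of 14 (either carbinol epimer) | C=C(C)CC(O)(c1c(OC)cc(OC)cc1OC)[C@H]1CC[C@@](C)(O)[C@H]2C[C@@H](C(C)(C)O)CC[C@]12C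
F12 | step 9 | saturated tertiary benzylic alcohol: 4-[1-hydroxy-3-methyl-1-(2,4,6-trimethoxyphenyl)butyl] analogue of 14 (either carbinol epimer) | CC(C)CC(O)(c1c(OC)cc(OC)cc1OC)[C@H]1CC[C@@](C)(O)[C@H]2C[C@@H](C(C)(C)O)CC[C@]12C
F13 | step 12 | 3,5-diethenyl analogue of 17: (1R,4R,4aR,7S,8aS)-4-[(1R)-1-(3,5-diethenyl-2,4,6-trimethoxyphenyl)-3-methylbutyl]-7-(2-hydroxypropan-2-yl)-1,4a-dimethyldecahydronaphthalen-1-ol | CC(C)C[C@@H](c1c(OC)c(C=C)c(OC)c(C=C)c1OC)[C@H]1CC[C@@](C)(O)[C@H]2C[C@@H](C(C)(C)O)CC[C@]12C
A1 | alternative 1 | 3-ene cascade product (target lacking the C4 hydroxyl) | CC(C)C[C@@H](c1c(O)c(C=O)c(O)c(C=O)c1O)[C@H]1CC=C(C)[C@H]2C[C@@H](C(C)(C)O)CC[C@]12C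
A2 | alternative 1 | (7S)-hedycaryol | CC(C)(O)[C@H]1CC/C(C)=C/CC/C(C)=C/C1
A3 | alternative 1 | 2,4,6-trihydroxybenzene-1,3-dicarbaldehyde | O=Cc1c(O)cc(O)c(C=O)c1O
A4 | alternative 1 | 3-methylbutanal | CC(C)CC=O
A5 | alternative 1 | ortho-quinone methide from A3 and A4 (one tautomer) | CC(C)CC=C1C(=O)C(C=O)=C(O)C(C=O)=C1O
A6 | alternative 2 | cis-fused 4,7-diketone with C8=C9 alkene | CC(C)C[C@@H](c2c(OC)cc(OC)cc2OC)[C@H]1CCC(=O)[C@@H]3CC(=O)C=C[C@]13C
A7 | alternative 2 | aldehyde-tethered 4-methylcyclohexa-2,5-dienone precursor | CC(C)C[C@@H](c1c(OC)cc(OC)cc1OC)[C@@H](CCC=O)C1(C)C=CC(=O)C=C1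
A8 | alternative 3 | trans-decalone with C11 carbinol and C8 hydroxyl | CCOC(=O)[C@H]1CCC(=O)[C@H]2C[C@@H](C(C)(C)O)[C@H](O)C[C@]12C
A9 | alternative 3 | C5-prenyl C10-(2-oxoethyl) cyclohexanone precursor | CCOC(=O)[C@H]1CCC(=O)[C@@H](CC=C(C)C)[C@]1(C)CC=O
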